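The route rests on the C5–C10 bond, the fusion bond shared by rings A and B. C10 is flanked by the C1 carbinol and C5 by oxygenated C4. Once this bond is removed, the decalin unfolds into a ten-membered carbocycle in which a C1–C10 oxirane faces an E C4=C5 alkene. Cp2TiCl breaks the oxirane at C10 and C10 bonds to C5 through the ring interior. One operation delivers rings A and B, the C5 and C10 stereocentres, the C1 hydroxyl and a 4(15)-alkene for O4 and O15. The precursor is a (4E)-1,10-epoxygermacr-4-ene with the C7 isopropyl group, a 6-acetate and a 9-silyl ether whose oxygen is syn to the oxirane oxygen.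

Key step: step 12

Numbering: eudesmane/germacrane locants are used for all compounds, open-chain ones included.
- C10 carries methyl C14.
- C1 and C9 are the carbinol carbons on C10.
- C5 is the ring-fusion CH.
- C4 carries O4 and C15H2–O15.
- C6 carries O6.
- C7 carries the isopropyl group (C11–C13).
- The acetate terminus of geranyl acetate is C6, and its E-methyl carbon becomes C9.

Stereochemical remark: the target is 1S,4S,5R,6R,7R,9R,10S.
- O1, O4, O6, O9 and the isopropyl group are equatorial. C14 and C15 are axial on one face.
- Equatorial O9 is anti to C10–C5, so in the macrocycle O9 must be syn (threo) to the oxirane oxygen.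
- A titanium–tartrate epoxidation of a secondary allylic alcohol gives the anti (erythro) isomer, so an inversion at C9 is built in (step 4).
- The configurations used for the macrocycle and the decalin agree with the target at C1, C5, C6, C7, C9 and C10.

Protecting-group remark: equatorial O1 and O9 form a 1,3-diol that would compete for the orthoester reagent. O6 (acetate) and O9 (TBS) are therefore differentiated, and O9 is released last.

Assumption: trimethyl orthocinnamate is treated as not purchasable and is made from cinnamonitrile (steps 15 and 16).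

Step 1
Reactants: 1 geranyl acetate
Product: 2 (2E,6E)-3,7-dimethyl-8-oxoocta-2,6-dien-1-yl acetate (8-oxogeranyl acetate; CHO = C9)
Conditions: SeO2 (1.0 equiv), EtOH (95 %), reflux
Reagents that add atoms: selenium dioxide O=[Se]=O
Why: Riley allylic oxidation (ene reaction, then [2,3]-sigmatropic shift) picks the electron-richer terminal alkene and its E-methyl group, so C1=C10 stays E, the methyl group is raised to the aldehyde, and the alkene deactivated by the allylic acetate is left alone.

Step 2
Reactants: 2 8-oxogeranyl acetate; 3 prenyl chloride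
Product: 5 rac-(2E,6E)-8-hydroxy-3,7,11-trimethyldodeca-2,6,10-trien-1-yl acetate (rac-8-hydroxyfarnesyl acetate; carbinol = C9), via prenylbarium chloride 4 (not isolated)
Conditions: BaI2, lithium biphenylide (2 equiv), THF, rt; 3, −78 °C; then 2, −78 °C
Reagents that add atoms: prenyl chloride (3) CC(C)=CCCl
Why: Allylbarium carbonyl addition: prenyl-magnesium, -zinc, -indium or -chromium reagents bond through the tertiary γ-carbon, whereas prenylbarium chloride adds 1,2 to aldehydes through its primary α-carbon at −78 °C, which gives the linear C9–C8–C7=C11 chain; the aldehyde outruns the acetate and C9 is formed racemic.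

Step 3
Reactants: 5 rac-8-hydroxyfarnesyl acetate
Product: 6 (2E,6S,7S,8S)-6,7-epoxy-8-hydroxy-3,7,11-trimethyldodeca-2,10-dien-1-yl acetate (1S,9S,10S in ring numbering; O9 anti to the oxirane oxygen)
Conditions: Ti(OiPr)4 (10 mol %), L-(+)-DIPT (12 mol %), t-BuOOH (0.45 equiv), 4 Å MS, CH2Cl2, −20 °C
Reagents that add atoms: tert-butyl hydroperoxide CC(C)(C)OO
Why: Sharpless kinetic resolution: with L-(+)-DIPT the (9S)-alcohol is epoxidised much faster than its antipode and on one face only, which sets 1S and 10S as the target needs, but the carbinol oxygen ends anti (erythro) to the oxirane oxygen, so C9 still has to be inverted; the homoallylic prenyl alkene and the remote C4=C5 alkene are not directed and stay, and the slow (9R)-alcohol is separated.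

Step 4
Reactants: 6 anti-epoxy alcohol
Product: 7 (2E,6S,7R,8R)-6,7-epoxy-8-(4-nitrobenzoyloxy)-3,7,11-trimethyldodeca-2,10-dien-1-yl acetate (9R; O9 syn to the oxirane oxygen)
Conditions: 4-O2NC6H4CO2H, PPh3, DIAD, toluene, 0 °C to rt
Reagents that add atoms: 4-nitrobenzoic acid O=C(O)c1ccc(cc1)[N+](=O)[O-]
Why: Mitsunobu reaction: SN2 displacement at the activated carbinol inverts C9 to 9R and gives the syn (threo) relation that equatorial O9 requires; the strongly acidic 4-nitrobenzoic acid is the standard partner for hindered carbinols, and the neighbouring quaternary carbon is tied back in the three-membered ring, which keeps the rear side of C9 open.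

Step 5
Reactants: 7 syn-epoxy 4-nitrobenzoate
Product: 8 (2E,6S,7S,8R)-6,7-epoxy-3,7,11-trimethyldodeca-2,10-diene-1,8-diol
Conditions: K2CO3 (0.2 equiv), MeOH, 0 °C
Reagents that add atoms: none
Why: Zemplén-type transesterification removes the activated benzoate and the primary acetate in one operation without touching a stereocentre, and catalytic carbonate at 0 °C is too mild for a Payne shift onto the fully substituted C10.

Step 6
Reactants: 8 epoxy diol
Product: 9 (2E,6S,7S,8R)-6,7-epoxy-8-hydroxy-3,7,11-trimethyldodeca-2,10-dienal (CHO = C6)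
Conditions: MnO2, CH2Cl2, rt
Reagents that add atoms: none
Why: Chemoselective allylic oxidation: MnO2 oxidises only the allylic primary alcohol at C6 and keeps the E geometry, while the C9 carbinol, no longer allylic, is not attacked.

Step 7
Reactants: 9 hydroxy enal
Product: 10 (2E,6S,7R,8R)-8-(tert-butyldimethylsilyloxy)-6,7-epoxy-3,7,11-trimethyldodeca-2,10-dienal
Conditions: TBSOTf, 2,6-lutidine, CH2Cl2, −78 °C
Reagents that add atoms: tert-butyldimethylsilyl triflate CC(C)(C)[Si](C)(C)OS(=O)(=O)C(F)(F)F
Why: Silyl ether formation with the reactive triflate covers the hindered C9 hydroxyl at low temperature, where excess lutidine protects the oxirane and the enal; the ether prevents O9 from trapping the activated prenyl alkene in step 8.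

Step 8
Reactants: 10 silyloxy enal
Product: 11 (2E,6S,7R,8R)-8-(tert-butyldimethylsilyloxy)-10-chloro-6,7-epoxy-3,7,11-trimethyldodeca-2,11-dienal (both epimers at the CHCl carbon C7)
Conditions: NCS, PhSeCl (10 mol %), CH2Cl2, rt
Reagents that add atoms: N-chlorosuccinimide O=C1CCC(=O)N1Cl
Why: Selenium-catalysed ene-type allylic chlorination attacks the only electron-rich alkene (the enal alkene is deactivated) and moves the double bond into the isopropenyl position with chlorine on C7; the C7 epimers are of no consequence because both give the same allylmetal.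

Step 9
Reactants: 11 allylic chloride
Product: 13 (1S,4E,6S,7R,9R,10R)-9-(tert-butyldimethylsilyloxy)-1,10-epoxygermacra-4,11-dien-6-ol, via allylchromium dichloride 12 (not isolated)
Conditions: CrCl2 (8 equiv), THF–DMF, 2 mM (syringe pump), rt
Reagents that add atoms: none
Why: Intramolecular Nozaki–Hiyama–Kishi allylation: divalent chromium converts either epimer of 11 into the primary E-allylchromium species 12, which adds to the enal through its γ-carbon C7 in a chair Zimmerman–Traxler transition state, so O6 and C8 come out anti with the isopropenyl group on C7, and of the two anti pairs the one that keeps O6, the isopropenyl group and the O9 silyl ether on the periphery of the forming ring should prevail; high dilution suppresses oligomers, and C6–C7 closure onto a farnesal-type enal is known for germacrane rings.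

Step 10
Reactants: 13 macrocyclic alcohol
Product: 14 (1S,4E,6S,7R,9R,10R)-6-acetoxy-9-(tert-butyldimethylsilyloxy)-1,10-epoxygermacra-4,11-diene
Conditions: Ac2O, DMAP (cat.), pyridine, CH2Cl2, rt
Reagents that add atoms: acetic anhydride CC(=O)OC(C)=O
Why: DMAP-catalysed acetylation gives O6 a group that is orthogonal to the O9 silyl ether, keeps a free hydroxyl away from the titanium reagent, and matches the allylic acetate spectators that are standard in titanocene epoxide–alkene cyclisations.

Step 11
Reactants: 14 isopropenyl macrocycle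
Product: 15 (1S,4E,6R,7R,9R,10R)-6-acetoxy-9-(tert-butyldimethylsilyloxy)-1,10-epoxygermacr-4-ene (same spatial arrangement at C6; the descriptor changes with the priorities)
Conditions: H2 (1 atm), RhCl(PPh3)3 (10 mol %), benzene, rt
Reagents that add atoms: none
Why: Homogeneous hydrogenation with RhCl(PPh3)3 discriminates by substitution: the open 1,1-disubstituted isopropenyl group binds to rhodium, whereas the trisubstituted ring alkene, shielded on its inner face, does not; oxirane, allylic acetate and silyl ether are inert and no stereocentre is formed.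

Step 12
Reactants: 15 epoxygermacrene
Product: 19 (1S,5R,6R,7R,9R,10S)-6-acetoxy-9-(tert-butyldimethylsilyloxy)eudesm-4(15)-en-1-ol, via C10 radical 16 (not isolated), via C4 radical 17 (not isolated), via Cp2TiCl alkoxide 18 (not isolated)
Conditions: Cp2TiCl2 (2.5 equiv), Mn (8 equiv), THF (dry, degassed), rt, slow addition of 15; aqueous work-up
Reagents that add atoms: none
Why: Cp2TiCl, a trivalent titanium radical made in the flask, binds the oxirane oxygen and cleaves C10–O by single-electron transfer to leave the O1-titanated tertiary radical 16; C10 then bonds to C5 through the ring interior, and the tertiary radical 17 hands a C15 hydrogen to a second Cp2TiCl (mixed disproportionation), which leaves the 4(15)-alkene 18, hydrolysed to 19 on work-up. The closest known reaction type is the titanocene-mediated transannular cyclisation of 1(10)-epoxygermacr-4-enes to 1-hydroxyeudesm-4(15)-enes, supported by the epoxypolyprenyl acetate cyclisations that end in an exocyclic alkene beside an acetoxy-bearing carbon. The single new bond closes ring B (C5–C6–C7–C8–C9–C10) in the 6-exo mode and ring A (C1–C2–C3–C4–C5–C10) in the 6-endo mode. C1 keeps its oxirane configuration because its C–O bond is never touched, while C10 and C5 are set by the crown-like double-chair conformer of the ring, in which the substituents at C6, C7 and C9 lie on the periphery and C14 and C15 point to one face, so C5 reaches the side of C10 opposite the one that the oxygen has left and the fusion comes out trans with axial C14, axial H5 and equatorial O1. The step needs attack at C5 and not C4 (tertiary radical and a 6/6 ring pair against a secondary radical and a 5/7 pair), cyclisation faster than capture of 16 by titanium (short transannular C10···C5 distance, slow capture of tertiary radicals) and loss of a methyl rather than a ring hydrogen (bulk of Cp2TiCl; dry THF also shuts off reduction of 17). The silyl ether on O9 is a poor leaving group next to the radical, and the acetate on O6 neither binds nor quenches titanium.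

Step 13
Reactants: 19 eudesm-4(15)-en-1-ol
Product: 20 (1S,4S,5R,6R,7R,9R,10S)-6-acetoxy-9-(tert-butyldimethylsilyloxy)eudesmane-1,4,15-triol
Conditions: OsO4 (5 mol %), NMO, acetone–H2O, rt
Reagents that add atoms: N-methylmorpholine N-oxide C[N+]1([O-])CCOCC1; water O; OsO4 O=[Os](=O)(=O)=O (oxygen carrier)
Why: Upjohn dihydroxylation: the axial C14 methyl blocks its own face of the exocyclic alkene (1,3-diaxial approach), so OsO4 adds from the opposite, equatorial direction and places O4 equatorial (4S) and C15 axial, as the cage needs.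

Step 14
Reactants: 20 triol acetate
Product: 21 (1S,4S,5R,6R,7R,9R,10S)-9-(tert-butyldimethylsilyloxy)eudesmane-1,4,6,15-tetraol
Conditions: K2CO3 (0.3 equiv), MeOH, rt
Reagents that add atoms: none
Why: Zemplén-type transesterification frees O6 (helped by the neighbouring hydroxyls) and leaves the hindered silyl ether in place, so the 4,6,15-triol is open while the 1,9-diol stays half blocked.

Step 15
Reactants: 22 (E)-cinnamonitrile
Product: 23 methyl (E)-cinnamimidate hydrochloride
Conditions: HCl (g), MeOH (1.1 equiv), Et2O, 0 °C
Reagents that add atoms: methanol CO; hydrogen chloride Cl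
Why: Pinner reaction: the protonated nitrile takes up one methanol and the imidate salt crystallises from ether, which protects it from further reaction; the styryl double bond keeps its E geometry.

Step 16
Reactants: 23 imidate hydrochloride
Product: 24 trimethyl (E)-orthocinnamate
Conditions: MeOH (excess), hexane, rt
Reagents that add atoms: methanol CO
Why: Second stage of the Pinner orthoester synthesis: alcoholysis of the imidate salt at room temperature replaces nitrogen by two methoxy groups, and precipitation of NH4Cl together with extraction of the orthoester into hexane drives the exchange.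

Step 17
Reactants: 21 tetraol; 24 trimethyl orthocinnamate
Product: 25 9-O-tert-butyldimethylsilyl ether of the target (4,6,15-orthocinnamate cage closed)
Conditions: 24 (1.2 equiv), PPTS (10 mol %), 4 Å MS, CH2Cl2, rt; Et3N quench
Reagents that add atoms: trimethyl orthocinnamate (24) COC(OC)(OC)/C=C/c1ccccc1
Why: Acid-catalysed orthoester exchange: O15, O4 and O6 replace the three methoxy groups stepwise, removal of methanol drives the equilibrium to the 2,7,8-trioxabicyclo[3.2.1]octane, and only one configuration of the orthoester carbon can bridge equatorial O4, equatorial O6 and the axial C15–O15 arm; O1 has no free partner and cannot form a cyclic orthoester.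

Step 18
Reactants: 25 silylated orthoester
Product: 26 target CNP0252898.1
Conditions: TBAF, THF, rt to 40 °C
Reagents that add atoms: none
Why: Fluoride-induced desilylation frees O9 under basic, non-aqueous-acid conditions, to which the orthoester cage and the styryl group are inert.

Compound list

1 | geranyl acetate | CC(C)=CCC/C(C)=C/COC(C)=O | starting material
2 | (2E,6E)-8-oxogeranyl acetate | O=C/C(C)=C/CC/C(C)=C/COC(C)=O | intermediate
3 | prenyl chloride | CC(C)=CCCl | starting material
4 | prenylbarium chloride (not isolated) | CC(C)=CC[Ba]Cl | intermediate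
5 | rac-(2E,6E)-8-hydroxyfarnesyl acetate | CC(C)=CCC(O)/C(C)=C/CC/C(C)=C/COC(C)=O | intermediate
6 | (1S,9S,10S)-anti-epoxy alcohol | CC(C)=CC[C@H](O)[C@]1(C)O[C@H]1CC/C(C)=C/COC(C)=O | intermediate
7 | (9R)-syn-epoxy 4-nitrobenzoate | CC(C)=CC[C@@H](OC(=O)c1ccc(cc1)[N+](=O)[O-])[C@]1(C)O[C@H]1CC/C(C)=C/COC(C)=O | intermediate
8 | (1S,9R,10S)-syn-epoxy diol | CC(C)=CC[C@@H](O)[C@]1(C)O[C@H]1CC/C(C)=C/CO | intermediate
9 | syn-epoxy hydroxy enal | CC(C)=CC[C@@H](O)[C@]1(C)O[C@H]1CC/C(C)=C/C=O | intermediate
10 | 9-O-TBS epoxy enal | CC(C)=CC[C@@H](O[Si](C)(C)C(C)(C)C)[C@]1(C)O[C@H]1CC/C(C)=C/C=O | intermediate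
11 | secondary allylic chloride (C7 epimers) | C=C(C)C(Cl)C[C@@H](O[Si](C)(C)C(C)(C)C)[C@]1(C)O[C@H]1CC/C(C)=C/C=O | intermediate
12 | primary E-allylchromium dichloride (not isolated) | Cl[Cr](Cl)C/C(C)=C/C[C@@H](O[Si](C)(C)C(C)(C)C)[C@]1(C)O[C@H]1CC/C(C)=C/C=O | intermediate
13 | (1S,4E,6S,7R,9R,10R)-9-TBSO-1,10-epoxygermacra-4,11-dien-6-ol | C=C(C)[C@H]1C[C@@H](O[Si](C)(C)C(C)(C)C)[C@]2(C)O[C@H]2CC/C(C)=C/[C@@H]1O | intermediate
14 | 6-acetate of 13 | C=C(C)[C@H]1C[C@@H](O[Si](C)(C)C(C)(C)C)[C@]2(C)O[C@H]2CC/C(C)=C/[C@@H]1OC(C)=O | intermediate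
15 | (1S,4E,6R,7R,9R,10R)-6-acetoxy-9-TBSO-1,10-epoxygermacr-4-ene (key-step precursor) | CC(C)[C@H]1C[C@@H](O[Si](C)(C)C(C)(C)C)[C@]2(C)O[C@H]2CC/C(C)=C/[C@@H]1OC(C)=O | intermediate
16 | O1-titanated tertiary C10 radical (not isolated) | CC(C)[C@H]1C[C@@H](O[Si](C)(C)C(C)(C)C)[C](C)[C@@H](O[Ti](Cl)(C2C=CC=C2)C2C=CC=C2)CC/C(C)=C/[C@@H]1OC(C)=O | intermediate
17 | cyclised tertiary C4 radical (not isolated) | CC(C)[C@H]1C[C@@H](O[Si](C)(C)C(C)(C)C)[C@@]2(C)[C@H]([C@@H]1OC(C)=O)[C](C)CC[C@@H]2O[Ti](Cl)(C3C=CC=C3)C3C=CC=C3 | intermediate
18 | Cp2TiCl alkoxide of 19 (not isolated) | CC(C)[C@H]1C[C@@H](O[Si](C)(C)C(C)(C)C)[C@@]2(C)[C@H]([C@@H]1OC(C)=O)C(=C)CC[C@@H]2O[Ti](Cl)(C3C=CC=C3)C3C=CC=C3 | intermediate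
19 | (1S,5R,6R,7R,9R,10S)-6-acetoxy-9-TBSO-eudesm-4(15)-en-1-ol (key-step product) | CC(C)[C@H]1C[C@@H](O[Si](C)(C)C(C)(C)C)[C@@]2(C)[C@H]([C@@H]1OC(C)=O)C(=C)CC[C@@H]2O | intermediate
20 | (4S)-6-acetoxy-9-TBSO-eudesmane-1,4,15-triol | CC(C)[C@H]1C[C@@H](O[Si](C)(C)C(C)(C)C)[C@@]2(C)[C@H]([C@@H]1OC(C)=O)[C@](O)(CO)CC[C@@H]2O | intermediate
21 | 9-TBSO-eudesmane-1,4,6,15-tetraol | CC(C)[C@H]1C[C@@H](O[Si](C)(C)C(C)(C)C)[C@@]2(C)[C@H]([C@@H]1O)[C@](O)(CO)CC[C@@H]2O | intermediate
22 | (E)-cinnamonitrile | N#C/C=C/c1ccccc1 | starting material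
23 | methyl (E)-cinnamimidate hydrochloride | COC(=[NH2+])/C=C/c1ccccc1.[Cl-] | intermediate
24 | trimethyl (E)-orthocinnamate | COC(OC)(OC)/C=C/c1ccccc1 | intermediate
25 | 9-O-TBS ether of the target | CC(C)[C@H]1C[C@@H](O[Si](C)(C)C(C)(C)C)[C@@]2(C)[C@@H]3[C@@H]1O[C@]1(/C=C/c4ccccc4)OC[C@@]3(CC[C@@H]2O)O1 | intermediate
26 | CNP0252898.1, 4,6,15-orthocinnamate of (1S,4S,5R,6R,7R,9R,10S)-eudesmane-1,4,6,9,15-pentaol | CC(C)[C@H]1C[C@@H](O)[C@@]2(C)[C@@H]3[C@@H]1O[C@]1(/C=C/c4ccccc4)OC[C@@]3(CC[C@@H]2O)O1 | target

Total step count: 18. Longest linear sequence: 16 (steps 1–14, 17, 18). Steps 15 and 16 form a two-step side branch.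

Three steps most likely to fail

Step 12. Three things may go wrong:
- Titanium may capture the C10 radical before ring closure, which deoxygenates the oxirane.
- A minor ring conformer may react, which erodes the trans fusion.
- The C4 radical may terminate by hydrogen uptake or by loss of a ring hydrogen.

The fallback leaves the radical manifold for a polar, Lewis-acid-induced opening, which needs a non-participating group on O6. It sets out from 13. TESOTf/2,6-lutidine gives the 6-O-triethylsilyl ether F1. H2/RhCl(PPh3)3 gives the isopropyl macrocycle F2. BF3·OEt2 (CH2Cl2, −78 °C) opens the oxirane with rear-side attack of C5 on C10, and proton loss from the C4 cation gives the 6-O-triethylsilyl decalin F3; regioisomeric proton loss has to be removed by chromatography. OsO4/NMO gives the triol F4. PPTS in MeOH cleaves only the triethylsilyl ether, and the route is rejoined at 21.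

Step 9. Facial selectivity toward the resident C9/C10/C1 centres may be poor, and oligomerisation may compete with ring closure.

Step 4. Displacement at a carbinol next to a fully substituted carbon may be sluggish, and elimination may take over. The fallback keeps C9 and inverts the two oxirane carbons instead. It sets out from 5 (or from its (9R)-enantiomer left over in step 3). Sharpless resolution with D-(−)-DIPT gives the (1R,9R,10R)-anti-epoxy alcohol F5. Boc2O/DMAP gives the tert-butyl carbonate F6. BF3·OEt2 (CH2Cl2, −78 °C) triggers 5-exo attack of the carbonate on tertiary C10 with inversion and gives the 9,10-cyclic carbonate with a free C1 hydroxyl F7. MsCl/Et3N gives the C1 mesylate F8. K2CO3 in MeOH cleaves carbonate and acetate, and the C10 alkoxide displaces the mesylate with inversion at C1, which rejoins the route at 8.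

Further compounds

F1 | step 12 | 6-O-triethylsilyl ether of 13 | C=C(C)[C@H]1C[C@@H](O[Si](C)(C)C(C)(C)C)[C@]2(C)O[C@H]2CC/C(C)=C/[C@@H]1O[Si](CC)(CC)CC
F2 | step 12 | 6-O-triethylsilyl-9-O-TBS-1,10-epoxygermacr-4-ene | CC(C)[C@H]1C[C@@H](O[Si](C)(C)C(C)(C)C)[C@]2(C)O[C@H]2CC/C(C)=C/[C@@H]1O[Si](CC)(CC)CC
F3 | step 12 | 6-O-triethylsilyl-9-O-TBS-eudesm-4(15)-en-1-ol | CC(C)[C@H]1C[C@@H](O[Si](C)(C)C(C)(C)C)[C@@]2(C)[C@H]([C@@H]1O[Si](CC)(CC)CC)C(=C)CC[C@@H]2O
F4 | step 12 | 6-O-triethylsilyl-9-O-TBS-eudesmane-1,4,15-triol | CC(C)[C@H]1C[C@@H](O[Si](C)(C)C(C)(C)C)[C@@]2(C)[C@H]([C@@H]1O[Si](CC)(CC)CC)[C@](O)(CO)CC[C@@H]2O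
F5 | step 4 | (1R,9R,10R)-anti-epoxy alcohol (mirror image of 6) | CC(C)=CC[C@@H](O)[C@@]1(C)O[C@@H]1CC/C(C)=C/COC(C)=O
F6 | step 4 | tert-butyl carbonate of F5 | CC(C)=CC[C@@H](OC(=O)OC(C)(C)C)[C@@]1(C)O[C@@H]1CC/C(C)=C/COC(C)=O
F7 | step 4 | 9,10-cyclic carbonate with free C1 hydroxyl (C10 inverted) | CC(C)=CC[C@H]1OC(=O)O[C@]1(C)[C@H](O)CC/C(C)=C/COC(C)=O
F8 | step 4 | C1 mesylate of F7 | CC(C)=CC[C@H]1OC(=O)O[C@]1(C)[C@H](OS(C)(=O)=O)CC/C(C)=C/COC(C)=O
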